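The route builds ring C of the 5,7-dihydroxyflavanone half by one-carbon ring expansion of a coumaranone. The key step exploits the C3 methylene of that ring, which lies between the C4 carbonyl and the O1-bound C2. It is installed as the CH2 of a cyclopropane fused to C2–C3 of a 3-silyloxybenzofuran, and FeCl3 cleaves the fusion bond so that the five-membered furanone becomes the six-membered chromone in one operation. The precursor is a 2-oxabicyclo[3.1.0]hexane siloxycyclopropane fused to the dibenzyloxy ring A. Ligand-controlled asymmetric conjugate additions of arylboronic acids to this chromone and to a second, 8-arylated chromone then set C2 and C2'' and join the halves.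

Key step: step 4

Remark on the chemistry: the 3'–8'' biaryl axis has only three ortho substituents, all oxygen, so it is taken to rotate freely at room temperature and no axial configuration is assigned or controlled.

Step 1
Reactants: 1 4,6-dihydroxybenzofuran-3(2H)-one; 2 benzyl bromide
Product: 3 4,6-bis(benzyloxy)benzofuran-3(2H)-one
Conditions: BnBr (2.4 equiv), K2CO3, DMF, 60 °C
Reagents that add atoms: benzyl bromide, BrCc1ccccc1
Why: Williamson ether synthesis on both phenols, whose phenoxides should alkylate on oxygen well before the C2 enolate forms under carbonate conditions.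

Step 2
Reactants: 3 4,6-bis(benzyloxy)benzofuran-3(2H)-one; 4 trimethylsilyl trifluoromethanesulfonate
Product: 5 4,6-bis(benzyloxy)-3-(trimethylsilyloxy)benzofuran
Conditions: TMSOTf, Et3N, CH2Cl2, 0 °C
Reagents that add atoms: trimethylsilyl trifluoromethanesulfonate, C[Si](C)(C)OS(=O)(=O)C(F)(F)F
Why: Silyl enol ether formation by soft enolization, helped by the gain of benzofuran aromaticity on O-silylation.

Step 3
Reactants: 5 4,6-bis(benzyloxy)-3-(trimethylsilyloxy)benzofuran; 6 diiodomethane
Product: 7 4,6-bis(benzyloxy)-6b-(trimethylsilyloxy)-1a,6b-dihydro-1H-cyclopropa[b][1]benzofuran (racemic, cis ring fusion)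
Conditions: Et2Zn, CH2I2, CH2Cl2, 0 °C to rt; pyridine, then aq NaHCO3
Reagents that add atoms: diiodomethane, ICI
Why: Furukawa-modified Simmons–Smith cyclopropanation of the electron-rich C2=C3 enol ether bond; the two new stereocentres are necessarily cis, form as a racemate and are erased in step 4.

Step 4
Reactants: 7 4,6-bis(benzyloxy)-6b-(trimethylsilyloxy)-1a,6b-dihydro-1H-cyclopropa[b][1]benzofuran
Product: 9 5,7-bis(benzyloxy)-4H-chromen-4-one, via 2-chlorochromanone 8 (not isolated)
Conditions: FeCl3 (2.2 equiv), DMF, 0 °C to rt; then NaOAc, MeOH, reflux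
Reagents that add atoms: none
Why: FeCl3 should exchange the silyl group for a trivalent-iron cyclopropoxide, and inner-sphere electron transfer then gives the cyclopropyloxy radical, which breaks the ring-fusion bond C1a–C6b because that β-scission places the radical on the carbon bound to the ring oxygen (the future C2) and not on a primary CH2. Chlorine transfer from a second FeCl3 gives 2-chlorochromanone 8, and sodium acetate removes HCl across C2–C3, so the cyclopropane CH2 ends as C3 between C2 and the C4 carbonyl. The closest known reaction type is the Ito–Saegusa one-carbon ring expansion of cycloalkanone silyl enol ethers by cyclopropanation and FeCl3 oxidation. No ring is closed by a cyclization: the six-membered pyranone arises from the five-membered furanone by cleavage of the zero-atom bridge of the oxabicyclo[3.1.0]hexane, a ring expansion by one carbon. No stereocentre is formed; the two of 7 are erased and 9 is achiral. The step needs scission of the internal bond in preference to the outer C6b–CH2 bond, which the α-oxygen stabilisation of the radical should secure, and oxidation of the alkoxide in preference to the oxygenated arene, which the mild oxidant in DMF at 0 °C should secure.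

Step 5
Reactants: 10 1-(2,6-dihydroxy-4-methoxyphenyl)ethanone; 2 benzyl bromide
Product: 11 1-[2-(benzyloxy)-6-hydroxy-4-methoxyphenyl]ethanone
Conditions: BnBr (1.05 equiv), K2CO3, acetone, reflux
Reagents that add atoms: benzyl bromide, BrCc1ccccc1
Why: Williamson mono-etherification of a symmetric diol, which should stop after one alkylation because the remaining hydroxyl is held in a strong hydrogen bond to the acetyl group.

Step 6
Reactants: 11 1-[2-(benzyloxy)-6-hydroxy-4-methoxyphenyl]ethanone; 12 benzyltrimethylammonium dichloroiodate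
Product: 13 1-[6-(benzyloxy)-2-hydroxy-3-iodo-4-methoxyphenyl]ethanone
Conditions: BnMe3N·ICl2, NaHCO3, CH2Cl2/MeOH, rt
Reagents that add atoms: benzyltrimethylammonium dichloroiodate, C[N+](C)(C)Cc1ccccc1.Cl[I-]Cl
Why: Electrophilic aromatic iodination, expected ortho to the free chelated hydroxyl because that position is less shielded than the one between the two ether groups, as in the analogous 3'-iodination of 2'-hydroxy-4',6'-dimethoxyacetophenone.

Step 7
Reactants: 13 1-[6-(benzyloxy)-2-hydroxy-3-iodo-4-methoxyphenyl]ethanone; 14 N,N-dimethylformamide dimethyl acetal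
Product: 16 5-(benzyloxy)-8-iodo-7-methoxy-4H-chromen-4-one, via enaminone 15 (not isolated)
Conditions: Me2NCH(OMe)2, toluene, 100 °C; then conc. HCl, CH2Cl2, rt
Reagents that add atoms: N,N-dimethylformamide dimethyl acetal, COC(OC)N(C)C
Why: Enaminone condensation at the acetyl methyl followed by acid-promoted 6-endo addition of the phenol and loss of dimethylamine, the standard chromone synthesis from 2'-hydroxyacetophenones, which places the iodine at C8.

Step 8
Reactants: 16 5-(benzyloxy)-8-iodo-7-methoxy-4H-chromen-4-one; 17 [2-(benzyloxy)-5-chlorophenyl]boronic acid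
Product: 18 5-(benzyloxy)-8-[2-(benzyloxy)-5-chlorophenyl]-7-methoxy-4H-chromen-4-one
Conditions: Pd(PPh3)4 (5 mol%), K3PO4, dioxane/H2O, 85 °C
Reagents that add atoms: [2-(benzyloxy)-5-chlorophenyl]boronic acid, OB(O)c1cc(Cl)ccc1OCc1ccccc1
Why: Suzuki–Miyaura coupling in which the triphenylphosphine catalyst should insert into the carbon–iodine bond but leave the electron-rich aryl chloride untouched as the handle for step 10.

Step 9
Reactants: 18 5-(benzyloxy)-8-[2-(benzyloxy)-5-chlorophenyl]-7-methoxy-4H-chromen-4-one; 19 [4-(benzyloxy)phenyl]boronic acid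
Product: 20 (2S)-5-(benzyloxy)-8-[2-(benzyloxy)-5-chlorophenyl]-2-[4-(benzyloxy)phenyl]-7-methoxychroman-4-one
Conditions: Pd(OCOCF3)2 (5 mol%), (R)-t-BuPyOx (6 mol%), NH4PF6, H2O, ClCH2CH2Cl, 60 °C
Reagents that add atoms: [4-(benzyloxy)phenyl]boronic acid, OB(O)c1ccc(OCc2ccccc2)cc1
Why: Asymmetric conjugate addition of an arylboronic acid to a chromone under divalent-palladium pyridine–oxazoline catalysis (aryl transfer, insertion of C2=C3, protonolysis of the palladium enolate), in which the tert-butyl group of the ligand selects the face and the (R)-ligand is expected to give 2S by analogy with the (S)-ligand/(R)-product pairing on 3-substituted cyclohexenones, the antipodal ligand being used should a model run show the opposite sense.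

Step 10
Reactants: 20 (2S)-5-(benzyloxy)-8-[2-(benzyloxy)-5-chlorophenyl]-2-[4-(benzyloxy)phenyl]-7-methoxychroman-4-one; 21 tetrahydroxydiboron
Product: 22 {4-(benzyloxy)-3-[(2S)-5-(benzyloxy)-2-[4-(benzyloxy)phenyl]-7-methoxy-4-oxochroman-8-yl]phenyl}boronic acid
Conditions: B2(OH)4, KOAc, chloro(2-dicyclohexylphosphino-2',4',6'-triisopropylbiphenyl)[2-(2'-aminobiphenyl)]palladium (2 mol%), XPhos, EtOH/THF, 80 °C
Reagents that add atoms: tetrahydroxydiboron, OB(O)B(O)O
Why: Miyaura-type borylation of the aryl chloride with a bulky biarylphosphine palladium catalyst, under acetate that is too weak a base to open the flavanone, so C2'' should stay intact.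

Step 11
Reactants: 22 {4-(benzyloxy)-3-[(2S)-5-(benzyloxy)-2-[4-(benzyloxy)phenyl]-7-methoxy-4-oxochroman-8-yl]phenyl}boronic acid; 9 5,7-bis(benzyloxy)-4H-chromen-4-one
Product: 23 (2S)-5-(benzyloxy)-8-{2-(benzyloxy)-5-[(2S)-5,7-bis(benzyloxy)-4-oxochroman-2-yl]phenyl}-2-[4-(benzyloxy)phenyl]-7-methoxychroman-4-one
Conditions: 9 (2 equiv), Pd(OCOCF3)2 (10 mol%), (R)-t-BuPyOx (12 mol%), NH4PF6, H2O, ClCH2CH2Cl, 60 °C
Reagents that add atoms: none
Why: The same divalent-palladium asymmetric conjugate addition, now joining the two halves at C2–C1', with the new C2 stereocentre (S) set by the ligand alone because the existing C2'' centre is too remote to interfere.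

Step 12
Reactants: 23 (2S)-5-(benzyloxy)-8-{2-(benzyloxy)-5-[(2S)-5,7-bis(benzyloxy)-4-oxochroman-2-yl]phenyl}-2-[4-(benzyloxy)phenyl]-7-methoxychroman-4-one
Product: 24 (2S)-8-{5-[(2S)-5,7-dihydroxy-4-oxochroman-2-yl]-2-hydroxyphenyl}-5-hydroxy-2-(4-hydroxyphenyl)-7-methoxychroman-4-one
Conditions: H2 (1 atm), Pd/C, EtOAc/MeOH, rt
Reagents that add atoms: none
Why: Hydrogenolysis of the five benzyl ethers under neutral conditions, which should spare the methyl ether, the electron-rich aryl ketones and both base-labile C2 stereocentres.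

Compound list
1 | 4,6-dihydroxybenzofuran-3(2H)-one | O=C1COc2cc(O)cc(O)c21 | starting material
2 | benzyl bromide | BrCc1ccccc1 | starting material
3 | 4,6-bis(benzyloxy)benzofuran-3(2H)-one | O=C1COc2cc(OCc3ccccc3)cc(OCc3ccccc3)c21 | intermediate
4 | trimethylsilyl trifluoromethanesulfonate | C[Si](C)(C)OS(=O)(=O)C(F)(F)F | starting material
5 | 4,6-bis(benzyloxy)-3-(trimethylsilyloxy)benzofuran | C[Si](C)(C)Oc1coc2cc(OCc3ccccc3)cc(OCc3ccccc3)c12 | intermediate
6 | diiodomethane | ICI | starting material
7 | 4,6-bis(benzyloxy)-6b-(trimethylsilyloxy)-1a,6b-dihydro-1H-cyclopropa[b][1]benzofuran (racemic, cis-fused) | C[Si](C)(C)OC12CC1Oc1cc(OCc3ccccc3)cc(OCc3ccccc3)c12 | intermediate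
8 | 5,7-bis(benzyloxy)-2-chlorochroman-4-one (racemic) | O=C1CC(Cl)Oc2cc(OCc3ccccc3)cc(OCc3ccccc3)c21 | intermediate (not isolated)
9 | 5,7-bis(benzyloxy)-4H-chromen-4-one | O=c1ccoc2cc(OCc3ccccc3)cc(OCc3ccccc3)c12 | intermediate
10 | 1-(2,6-dihydroxy-4-methoxyphenyl)ethanone | CC(=O)c1c(O)cc(OC)cc1O | starting material
11 | 1-[2-(benzyloxy)-6-hydroxy-4-methoxyphenyl]ethanone | CC(=O)c1c(O)cc(OC)cc1OCc1ccccc1 | intermediate
12 | benzyltrimethylammonium dichloroiodate | C[N+](C)(C)Cc1ccccc1.Cl[I-]Cl | starting material
13 | 1-[6-(benzyloxy)-2-hydroxy-3-iodo-4-methoxyphenyl]ethanone | CC(=O)c1c(O)c(I)c(OC)cc1OCc1ccccc1 | intermediate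
14 | N,N-dimethylformamide dimethyl acetal | COC(OC)N(C)C | starting material
15 | (E)-1-[6-(benzyloxy)-2-hydroxy-3-iodo-4-methoxyphenyl]-3-(dimethylamino)prop-2-en-1-one | CN(C)/C=C/C(=O)c1c(O)c(I)c(OC)cc1OCc1ccccc1 | intermediate (not isolated)
16 | 5-(benzyloxy)-8-iodo-7-methoxy-4H-chromen-4-one | COc1cc(OCc2ccccc2)c2c(=O)ccoc2c1I | intermediate
17 | [2-(benzyloxy)-5-chlorophenyl]boronic acid | OB(O)c1cc(Cl)ccc1OCc1ccccc1 | starting material
18 | 5-(benzyloxy)-8-[2-(benzyloxy)-5-chlorophenyl]-7-methoxy-4H-chromen-4-one | COc1cc(OCc2ccccc2)c2c(=O)ccoc2c1-c1cc(Cl)ccc1OCc1ccccc1 | intermediate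
19 | [4-(benzyloxy)phenyl]boronic acid | OB(O)c1ccc(OCc2ccccc2)cc1 | starting material
20 | (2S)-5-(benzyloxy)-8-[2-(benzyloxy)-5-chlorophenyl]-2-[4-(benzyloxy)phenyl]-7-methoxychroman-4-one | COc1cc(OCc2ccccc2)c2c(c1-c1cc(Cl)ccc1OCc1ccccc1)O[C@H](c1ccc(OCc3ccccc3)cc1)CC2=O | intermediate
21 | tetrahydroxydiboron | OB(O)B(O)O | starting material
22 | {4-(benzyloxy)-3-[(2S)-5-(benzyloxy)-2-[4-(benzyloxy)phenyl]-7-methoxy-4-oxochroman-8-yl]phenyl}boronic acid | COc1cc(OCc2ccccc2)c2c(c1-c1cc(B(O)O)ccc1OCc1ccccc1)O[C@H](c1ccc(OCc3ccccc3)cc1)CC2=O | intermediate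
23 | (2S)-5-(benzyloxy)-8-{2-(benzyloxy)-5-[(2S)-5,7-bis(benzyloxy)-4-oxochroman-2-yl]phenyl}-2-[4-(benzyloxy)phenyl]-7-methoxychroman-4-one | COc1cc(OCc2ccccc2)c2c(c1-c1cc([C@@H]3CC(=O)c4c(OCc5ccccc5)cc(OCc5ccccc5)cc4O3)ccc1OCc1ccccc1)O[C@H](c1ccc(OCc3ccccc3)cc1)CC2=O | intermediate
24 | (2S)-8-{5-[(2S)-5,7-dihydroxy-4-oxochroman-2-yl]-2-hydroxyphenyl}-5-hydroxy-2-(4-hydroxyphenyl)-7-methoxychroman-4-one | COc1cc(O)c2c(c1-c1cc([C@@H]3CC(=O)c4c(O)cc(O)cc4O3)ccc1O)O[C@H](c1ccc(O)cc1)CC2=O | target

Total step count: 12.
Longest linear sequence: 8 steps (steps 5 to 12, from 10 to 24); the other branch (steps 1 to 4) joins at step 11.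

Steps most likely to fail

First, step 4, the key step. The siloxycyclopropane may open heterolytically at the outer C6b–CH2 bond on contact with Lewis-acidic iron or zinc salts, which would lead to a 2-methylcoumaranone without ring expansion. The trioxygenated arene may also be oxidised before the alkoxide. The fallback sets out from 5 and comes back at 9. Dibromocarbene (CHBr3, KOtBu, hexane, −20 °C to rt) should add to C2=C3 of 5. The dibromocyclopropane should open at once by loss of bromide with cleavage of the fusion bond, pushed by O1 and the silyloxy group, and loss of the silyl group should give 3-bromo-5,7-bis(benzyloxy)-4H-chromen-4-one F1. This is again a one-carbon expansion of the furanone, now through a cationic cyclopropyl-to-allyl opening and not a radical scission. Hydrodebromination of F1 (Pd(OAc)2, PPh3, HCO2H, Et3N, DMF, 60 °C) should then give 9.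

Second, step 11. Transfer and insertion of a bulky, electron-rich arylboronic acid into an electron-rich chromone may be so slow that protodeboronation of 22 outruns carbon–carbon bond formation, and ligand control may erode at the higher temperature then needed. The fallback sets out from 9 and 16 and comes back at 23; it moves the union of the halves from the conjugate addition to the biaryl bond.
- Chromone 9 should take up commercial [4-(benzyloxy)-3-chlorophenyl]boronic acid, used in excess, under the conditions of step 9 to give (2S)-5,7-bis(benzyloxy)-2-[4-(benzyloxy)-3-chlorophenyl]chroman-4-one F3.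
- Borylation of F3 as in step 10 should give {2-(benzyloxy)-5-[(2S)-5,7-bis(benzyloxy)-4-oxochroman-2-yl]phenyl}boronic acid F4.
- Separately, 16 and 19 under the conditions of step 9 should give (2S)-5-(benzyloxy)-2-[4-(benzyloxy)phenyl]-8-iodo-7-methoxychroman-4-one F5, since the redox-neutral divalent-palladium cycle should leave the carbon–iodine bond alone.
- Suzuki–Miyaura coupling of F4 with F5 (Pd(PPh3)4, K3PO4, dioxane/H2O, 70 °C) should then give 23.

Third, step 8. The coupling forms a biaryl with three ortho substituents and may be slow enough for base-induced opening of the 2-unsubstituted pyranone ring and protodeiodination to take over. The fallback sets out from 13 and comes back at 18. The Suzuki–Miyaura coupling is run one stage earlier, on the acetophenone, where no pyranone is present and the neighbouring phenoxide can assist: 13 and 17 (Pd(PPh3)4, K3PO4, dioxane/H2O, 85 °C) should give 1-[6-(benzyloxy)-3-[2-(benzyloxy)-5-chlorophenyl]-2-hydroxy-4-methoxyphenyl]ethanone F2. Chromone formation on F2 as in step 7 (Me2NCH(OMe)2, then HCl) should give 18.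

Further compounds
F1 | step 4 | 3-bromo-5,7-bis(benzyloxy)-4H-chromen-4-one | O=c1c(Br)coc2cc(OCc3ccccc3)cc(OCc3ccccc3)c12
F2 | step 8 | 1-[6-(benzyloxy)-3-[2-(benzyloxy)-5-chlorophenyl]-2-hydroxy-4-methoxyphenyl]ethanone | CC(=O)c1c(O)c(-c2cc(Cl)ccc2OCc2ccccc2)c(OC)cc1OCc1ccccc1
F3 | step 11 | (2S)-5,7-bis(benzyloxy)-2-[4-(benzyloxy)-3-chlorophenyl]chroman-4-one | O=C1C[C@@H](c2ccc(OCc3ccccc3)c(Cl)c2)Oc2cc(OCc3ccccc3)cc(OCc3ccccc3)c21
F4 | step 11 | {2-(benzyloxy)-5-[(2S)-5,7-bis(benzyloxy)-4-oxochroman-2-yl]phenyl}boronic acid | O=C1C[C@@H](c2ccc(OCc3ccccc3)c(B(O)O)c2)Oc2cc(OCc3ccccc3)cc(OCc3ccccc3)c21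
F5 | step 11 | (2S)-5-(benzyloxy)-2-[4-(benzyloxy)phenyl]-8-iodo-7-methoxychroman-4-one | COc1cc(OCc2ccccc2)c2c(c1I)O[C@H](c1ccc(OCc3ccccc3)cc1)CC2=O
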